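**Retrosynthetic overview**
- Selaginellin F ⇐ a 7-(arylethynyl)-8-(silyloxymethyl)-6H-benzo[c]chromen-6-one. The lactone carbonyl is the future methide carbon: two 4-(methoxymethoxy)phenyllithium additions open the lactone and free the 2'-OH, then acid removes all protecting groups and dehydrates the trityl alcohol to the quinone methide.
- Lactone ⇐ acyclic tetrayne aryl ester. One thermal hexadehydro-Diels–Alder reaction closes the central benzene ring and the pyranone ring together; the aryne carbons become the two adjacent ring CH groups by hydrogen transfer, and the spare alkyne of the diynoate is the arylethynyl arm.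
- Tetrayne ester ⇐ ortho-(1,3-diynyl)phenol (from 2,4-dihydroxybenzaldehyde by alkyne homologation and Cadiot–Chodkiewicz coupling) + 5-arylpenta-2,4-diynoic acid (from 4-iodophenol, bis(trimethylsilyl)butadiyne and CO2).
- Ring order: the resorcinol ring and the three 4-oxygenated benzene rings are bought; the central benzene ring and the lactone ring form together in step 9; the lactone ring is opened in step 10, where one bought phenol ring ends as the cyclohexadienone ring by tautomerisation.

Assumption: the target has no stereocentre and no configurationally defined double bond (the two 4-oxygenated rings on the methide carbon exchange by tautomerism), so the SMILES as given is the only stereoisomer and nothing has to be set stereochemically.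

**Route**

Step 1
Reactants: 1 2,4-dihydroxybenzaldehyde
Product: 2 2-hydroxy-4-(methoxymethoxy)benzaldehyde
Conditions: MOMCl (1.05 equiv), K2CO3 (1.1 equiv), acetone, 0 °C to rt
Reagents that add atoms: chloromethyl methyl ether (MOMCl), COCCl
Why: Williamson-type O-alkylation; the 4-OH is the more acidic, unhindered phenol while the 2-OH is held in a hydrogen bond to the aldehyde, so the single MOM group goes to O-4.

Step 2
Reactants: 2 2-hydroxy-4-(methoxymethoxy)benzaldehyde
Product: 3 2-ethynyl-5-(methoxymethoxy)phenol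
Conditions: Ohira–Bestmann reagent (1.5 equiv), K2CO3 (3 equiv), MeOH, 0 °C to rt; NH4Cl work-up
Reagents that add atoms: dimethyl (1-diazo-2-oxopropyl)phosphonate (Ohira–Bestmann reagent), COP(=O)(OC)C(=[N+]=[N-])C(C)=O
Why: Seyferth–Gilbert homologation in the Ohira–Bestmann variant (methanolysis of the reagent gives the diazomethylphosphonate anion, which turns ArCHO into ArC≡CH with loss of N2); the phenoxide slows the addition, hence the excess of reagent and base.

Step 3
Reactants: 4 tert-butyldimethyl(prop-2-yn-1-yloxy)silane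
Product: 5 [(3-bromoprop-2-yn-1-yl)oxy](tert-butyl)dimethylsilane
Conditions: NBS (1.1 equiv), AgNO3 (10 mol%), acetone, rt
Reagents that add atoms: N-bromosuccinimide, O=C1CCC(=O)N1Br
Why: Silver-catalysed electrophilic bromination of a terminal alkyne (the silver acetylide is brominated by NBS).

Step 4
Reactants: 3 2-ethynyl-5-(methoxymethoxy)phenol; 5 [(3-bromoprop-2-yn-1-yl)oxy](tert-butyl)dimethylsilane
Product: 6 2-{5-[(tert-butyldimethylsilyl)oxy]penta-1,3-diyn-1-yl}-5-(methoxymethoxy)phenol
Conditions: CuCl (5 mol%), NH2OH·HCl (30 mol%), n-BuNH2 (30% aq.)/Et2O, 0 °C, slow addition of 5, 30 min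
Reagents that add atoms: none
Why: Cadiot–Chodkiewicz coupling of the copper acetylide of 3 (monovalent copper kept reduced by hydroxylamine) with bromoalkyne 5 gives the unsymmetrical 1,3-diyne; 0 °C and a short reaction time keep the ortho-phenol from adding to the alkyne.

Step 5
Reactants: 7 4-iodophenol
Product: 8 1-iodo-4-(methoxymethoxy)benzene
Conditions: MOMCl (1.2 equiv), K2CO3 (1.5 equiv), acetone, rt
Reagents that add atoms: chloromethyl methyl ether (MOMCl), COCCl
Why: Williamson-type O-alkylation (MOM protection) of a phenol; 8 serves twice, in steps 6 and 10.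

Step 6
Reactants: 9 1,4-bis(trimethylsilyl)buta-1,3-diyne; 8 1-iodo-4-(methoxymethoxy)benzene
Product: 12 {[4-(methoxymethoxy)phenyl]buta-1,3-diyn-1-yl}trimethylsilane, via lithium diynide 10 (not isolated), via zinc diynide 11 (not isolated)
Conditions: 9 (1.3 equiv), MeLi·LiBr (1.3 equiv), THF, −78 °C to rt; ZnCl2 (1.4 equiv), 0 °C; then 8 (1.0 equiv), Pd(PPh3)4 (3 mol%), rt
Reagents that add atoms: none
Why: Selective mono-desilylation of 9 by MeLi·LiBr, transmetalation to zinc and Negishi alkynylation of the aryl iodide under zerovalent palladium catalysis.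

Step 7
Reactants: 12 {[4-(methoxymethoxy)phenyl]buta-1,3-diyn-1-yl}trimethylsilane
Product: 14 5-[4-(methoxymethoxy)phenyl]penta-2,4-diynoic acid, via lithium aryldiynide 13 (not isolated)
Conditions: MeLi·LiBr (1.05 equiv), THF, −78 °C to rt; CO2, −78 °C; 1 M HCl work-up
Reagents that add atoms: carbon dioxide, O=C=O
Why: Silicon-to-lithium exchange at the alkynylsilane followed by carboxylation of the lithium acetylide with CO2; the MOM ether is inert to both.

Step 8
Reactants: 6 2-{5-[(tert-butyldimethylsilyl)oxy]penta-1,3-diyn-1-yl}-5-(methoxymethoxy)phenol; 14 5-[4-(methoxymethoxy)phenyl]penta-2,4-diynoic acid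
Product: 15 2-{5-[(tert-butyldimethylsilyl)oxy]penta-1,3-diyn-1-yl}-5-(methoxymethoxy)phenyl 5-[4-(methoxymethoxy)phenyl]penta-2,4-diynoate
Conditions: DCC (1.1 equiv), DMAP (5 mol%), CH2Cl2, −20 to 0 °C
Reagents that add atoms: none
Why: Steglich esterification of the only free hydroxyl group; low temperature and catalytic DMAP limit conjugate addition to the activated diynoate.

Step 9
Reactants: 15 2-{5-[(tert-butyldimethylsilyl)oxy]penta-1,3-diyn-1-yl}-5-(methoxymethoxy)phenyl 5-[4-(methoxymethoxy)phenyl]penta-2,4-diynoate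
Product: 17 8-{[(tert-butyldimethylsilyl)oxy]methyl}-3-(methoxymethoxy)-7-{[4-(methoxymethoxy)phenyl]ethynyl}-6H-benzo[c]chromen-6-one, via benzyne 16 (not isolated)
Conditions: cyclooctane (0.005 M), 150 °C, sealed tube, Ar, 16 h
Reagents that add atoms: none
Why: Proposed new method: a thermal intramolecular hexadehydro-Diels–Alder reaction in which the arene-bound 1,3-diyne is the four-carbon partner and the ester-activated alkyne of the diynoate the two-carbon partner; the first C–C bond (arene-bound diyne carbon to the ester α-carbon) closes the six-membered lactone, the resulting diradical closes at the unhindered CH2OTBS-bearing diyne terminus rather than at the aryl-bearing one, so the central benzene ring and the pyranone ring form together as benzyne 16 with the arylethynyl arm left over, and 16 then takes two vicinal hydrogens from cyclooctane in a concerted transfer to give the two adjacent ring CH groups with no stereocentre formed; the closest known reactions are ketone- and ester-tethered tetrayne hexadehydro-Diels–Alder cyclisations with three-atom tethers (giving 1-alkynylfluorenones and phthalides) and the reduction of such benzynes by cyclic alkanes, the new elements being the four-atom aryl ester tether (the ester must reach its less stable conformation, hence 150 °C) and the selection between the two diynes.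

Step 10
Reactants: 17 8-{[(tert-butyldimethylsilyl)oxy]methyl}-3-(methoxymethoxy)-7-{[4-(methoxymethoxy)phenyl]ethynyl}-6H-benzo[c]chromen-6-one; 8 1-iodo-4-(methoxymethoxy)benzene
Product: 21 selaginellin F, via aryllithium 18 (not isolated), via keto phenoxide 19 (not isolated), via triaryl carbinol 20 (not isolated)
Conditions: 8 (5 equiv), t-BuLi (10 equiv), THF, −78 °C; add 17, −78 °C to rt; then MeOH, conc. aq. HCl (to 3 M), 40 °C; NaHCO3 work-up
Reagents that add atoms: none
Why: Iodine–lithium exchange, then double 1,2-addition of the aryllithium to the aryl ester (lactone opening to the keto phenoxide, then addition to the ketone), then acid-mediated cleavage of the four MOM acetals and the silyl ether and E1 dehydration of the doubly para-hydroxylated trityl alcohol to the fuchsone-type quinone methide; no stereocentre is formed and the two 4-oxygenated rings on the methide carbon are interchangeable by tautomerism.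

**Compound list**

1 | 2,4-dihydroxybenzaldehyde | O=Cc1ccc(O)cc1O | starting material
2 | 2-hydroxy-4-(methoxymethoxy)benzaldehyde | O=Cc1ccc(OCOC)cc1O | intermediate
3 | 2-ethynyl-5-(methoxymethoxy)phenol | C#Cc1ccc(OCOC)cc1O | intermediate
4 | tert-butyldimethyl(prop-2-yn-1-yloxy)silane | C#CCO[Si](C)(C)C(C)(C)C | starting material
5 | [(3-bromoprop-2-yn-1-yl)oxy](tert-butyl)dimethylsilane | BrC#CCO[Si](C)(C)C(C)(C)C | intermediate
6 | 2-{5-[(tert-butyldimethylsilyl)oxy]penta-1,3-diyn-1-yl}-5-(methoxymethoxy)phenol | COCOc1ccc(C#CC#CCO[Si](C)(C)C(C)(C)C)c(O)c1 | intermediate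
7 | 4-iodophenol | Oc1ccc(I)cc1 | starting material
8 | 1-iodo-4-(methoxymethoxy)benzene | COCOc1ccc(I)cc1 | intermediate
9 | 1,4-bis(trimethylsilyl)buta-1,3-diyne | C[Si](C)(C)C#CC#C[Si](C)(C)C | starting material
10 | lithium 4-(trimethylsilyl)buta-1,3-diyn-1-ide (not isolated) | [Li]C#CC#C[Si](C)(C)C | intermediate
11 | chloro[4-(trimethylsilyl)buta-1,3-diyn-1-yl]zinc (not isolated) | Cl[Zn]C#CC#C[Si](C)(C)C | intermediate
12 | {[4-(methoxymethoxy)phenyl]buta-1,3-diyn-1-yl}trimethylsilane | COCOc1ccc(C#CC#C[Si](C)(C)C)cc1 | intermediate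
13 | lithium 4-[4-(methoxymethoxy)phenyl]buta-1,3-diyn-1-ide (not isolated) | [Li]C#CC#Cc1ccc(OCOC)cc1 | intermediate
14 | 5-[4-(methoxymethoxy)phenyl]penta-2,4-diynoic acid | COCOc1ccc(C#CC#CC(=O)O)cc1 | intermediate
15 | 2-{5-[(tert-butyldimethylsilyl)oxy]penta-1,3-diyn-1-yl}-5-(methoxymethoxy)phenyl 5-[4-(methoxymethoxy)phenyl]penta-2,4-diynoate | COCOc1ccc(C#CC#CCO[Si](C)(C)C(C)(C)C)c(OC(=O)C#CC#Cc2ccc(OCOC)cc2)c1 | intermediate
16 | 9,10-didehydro-8-{[(tert-butyldimethylsilyl)oxy]methyl}-3-(methoxymethoxy)-7-{[4-(methoxymethoxy)phenyl]ethynyl}-6H-benzo[c]chromen-6-one, the aryne at C9–C10 (not isolated) | O=C1Oc2cc(OCOC)ccc2C2=C1C(C#Cc1ccc(OCOC)cc1)=C(CO[Si](C)(C)C(C)(C)C)C#C2 | intermediate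
17 | 8-{[(tert-butyldimethylsilyl)oxy]methyl}-3-(methoxymethoxy)-7-{[4-(methoxymethoxy)phenyl]ethynyl}-6H-benzo[c]chromen-6-one | O=C1Oc2cc(OCOC)ccc2-c2ccc(CO[Si](C)(C)C(C)(C)C)c(C#Cc3ccc(OCOC)cc3)c12 | intermediate
18 | [4-(methoxymethoxy)phenyl]lithium (not isolated) | [Li]c1ccc(OCOC)cc1 | intermediate
19 | lithium 4'-{[(tert-butyldimethylsilyl)oxy]methyl}-2'-[4-(methoxymethoxy)benzoyl]-4-(methoxymethoxy)-3'-{[4-(methoxymethoxy)phenyl]ethynyl}biphenyl-2-olate (not isolated) | [Li+].[O-]c1cc(OCOC)ccc1-c1ccc(CO[Si](C)(C)C(C)(C)C)c(C#Cc2ccc(OCOC)cc2)c1C(=O)c1ccc(OCOC)cc1 | intermediate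
20 | 2'-{hydroxybis[4-(methoxymethoxy)phenyl]methyl}-4'-{[(tert-butyldimethylsilyl)oxy]methyl}-4-(methoxymethoxy)-3'-{[4-(methoxymethoxy)phenyl]ethynyl}biphenyl-2-ol (not isolated) | OC(c1ccc(OCOC)cc1)(c1ccc(OCOC)cc1)c1c(-c2ccc(OCOC)cc2O)ccc(CO[Si](C)(C)C(C)(C)C)c1C#Cc1ccc(OCOC)cc1 | intermediate
21 | selaginellin F, 4-[(4-hydroxyphenyl){2',4'-dihydroxy-4-(hydroxymethyl)-3-[(4-hydroxyphenyl)ethynyl]biphenyl-2-yl}methylidene]cyclohexa-2,5-dien-1-one | O=C1C=CC(=C(c2ccc(O)cc2)c2c(-c3ccc(O)cc3O)ccc(CO)c2C#Cc2ccc(O)cc2)C=C1 | target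

**Step count**

Total: 10 steps. Longest linear sequence: 6 steps (1 → 2 → 3 → 6 → 15 → 17 → 21; the branch 7 → 8 → 12 → 14 → 15 → 17 → 21 is equally long).

**Three steps most likely to fail**

Step 9 (ring-forming cascade). Risks: the four-atom aryl ester tether may make the cycloaddition slow relative to decomposition of the tetrayne; the diradical may close at the aryl-bearing terminus and give the regioisomeric arene; the benzyne may be trapped by something other than cyclooctane.

Fallback, setting out from 3 and returning at 17: Sonogashira coupling of 3 with (E)-tert-butyl[(3-iodoprop-2-en-1-yl)oxy]dimethylsilane (Pd(PPh3)2Cl2, CuI, Et3N, rt) gives (E)-2-{5-[(tert-butyldimethylsilyl)oxy]pent-3-en-1-yn-1-yl}-5-(methoxymethoxy)phenol F1. Steglich esterification of F1 with 14 gives (E)-2-{5-[(tert-butyldimethylsilyl)oxy]pent-3-en-1-yn-1-yl}-5-(methoxymethoxy)phenyl 5-[4-(methoxymethoxy)phenyl]penta-2,4-diynoate F2. Heating F2 (toluene, 150–180 °C, with 2,6-di-tert-butyl-4-methylphenol as proton shuttle) brings about a tetradehydro-Diels–Alder reaction of the enyne with the ynoate to the isoaromatic cyclic allene 6H-benzo[c]chromen-6-one precursor F3. F3 aromatises by a hydrogen shift from its sp3 carbon to the central allene carbon and gives 17 directly, with no aryne and no external hydrogen donor.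

Step 10 (double addition and unmasking). Risks: the second aryllithium addition to the di-ortho-substituted ketone may stall at the lactolate/ketone stage; in the acid step the free 2'-OH can hold the trityl cation as the cyclic aryl ether (6,6-diaryl-6H-benzo[c]chromene), which is in reversible ring–chain equilibrium with the quinone methide.

Fallback, setting out from 17 and returning at 21: add only 1.1 equiv of 18 at −78 °C, warm to 0 °C so that the lactolate opens, and cap the phenoxide in the same flask with MOMCl to isolate [4'-{[(tert-butyldimethylsilyl)oxy]methyl}-2,4-bis(methoxymethoxy)-3'-{[4-(methoxymethoxy)phenyl]ethynyl}biphenyl-2'-yl][4-(methoxymethoxy)phenyl]methanone F4. Add the second aryl group as the organocerium reagent made from 18 and CeCl3 (THF, −78 to 0 °C) to give the fully protected [4'-{[(tert-butyldimethylsilyl)oxy]methyl}-2,4-bis(methoxymethoxy)-3'-{[4-(methoxymethoxy)phenyl]ethynyl}biphenyl-2'-yl]bis[4-(methoxymethoxy)phenyl]methanol F5. The methanolic HCl treatment of step 10 then converts F5 into 21.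

Step 4 (Cadiot–Chodkiewicz coupling on a free ortho-alkynylphenol). Risk: copper- and base-promoted 5-endo cyclisation of 3 or 6 to a benzofuran.

Fallback, setting out from 3 and returning at 6: silylate the phenol (TBSCl, imidazole, CH2Cl2) to tert-butyl[2-ethynyl-5-(methoxymethoxy)phenoxy]dimethylsilane F6. With no free phenol present, an oxidative Hay cross-coupling with an excess of 4 (CuCl, TMEDA, O2, acetone, rt) replaces the bromoalkyne coupling and gives tert-butyl{[5-(2-{[tert-butyl(dimethyl)silyl]oxy}-4-(methoxymethoxy)phenyl)penta-2,4-diyn-1-yl]oxy}dimethylsilane F7. KHF2 in MeOH (rt) cleaves only the aryl silyl ether of F7 and returns 6.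

**Further compounds**

F1 | step 9 | (E)-2-{5-[(tert-butyldimethylsilyl)oxy]pent-3-en-1-yn-1-yl}-5-(methoxymethoxy)phenol | COCOc1ccc(C#C/C=C/CO[Si](C)(C)C(C)(C)C)c(O)c1
F2 | step 9 | (E)-2-{5-[(tert-butyldimethylsilyl)oxy]pent-3-en-1-yn-1-yl}-5-(methoxymethoxy)phenyl 5-[4-(methoxymethoxy)phenyl]penta-2,4-diynoate | COCOc1ccc(C#C/C=C/CO[Si](C)(C)C(C)(C)C)c(OC(=O)C#CC#Cc2ccc(OCOC)cc2)c1
F3 | step 9 | isoaromatic cyclic allene, 8-{[(tert-butyldimethylsilyl)oxy]methyl}-3-(methoxymethoxy)-7-{[4-(methoxymethoxy)phenyl]ethynyl}-8H-benzo[c]chromen-6-one with cumulated double bonds C10a=C10=C9 | O=C1Oc2cc(OCOC)ccc2C2=C=CC(CO[Si](C)(C)C(C)(C)C)C(C#Cc3ccc(OCOC)cc3)=C12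
F4 | step 10 | [4'-{[(tert-butyldimethylsilyl)oxy]methyl}-2,4-bis(methoxymethoxy)-3'-{[4-(methoxymethoxy)phenyl]ethynyl}biphenyl-2'-yl][4-(methoxymethoxy)phenyl]methanone | COCOc1ccc(cc1)C(=O)c1c(-c2ccc(OCOC)cc2OCOC)ccc(CO[Si](C)(C)C(C)(C)C)c1C#Cc1ccc(OCOC)cc1
F5 | step 10 | [4'-{[(tert-butyldimethylsilyl)oxy]methyl}-2,4-bis(methoxymethoxy)-3'-{[4-(methoxymethoxy)phenyl]ethynyl}biphenyl-2'-yl]bis[4-(methoxymethoxy)phenyl]methanol | COCOc1ccc(cc1)C(O)(c1ccc(OCOC)cc1)c1c(-c2ccc(OCOC)cc2OCOC)ccc(CO[Si](C)(C)C(C)(C)C)c1C#Cc1ccc(OCOC)cc1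
F6 | step 4 | tert-butyl[2-ethynyl-5-(methoxymethoxy)phenoxy]dimethylsilane | C#Cc1ccc(OCOC)cc1O[Si](C)(C)C(C)(C)C
F7 | step 4 | tert-butyl{[5-(2-{[tert-butyl(dimethyl)silyl]oxy}-4-(methoxymethoxy)phenyl)penta-2,4-diyn-1-yl]oxy}dimethylsilane | COCOc1ccc(C#CC#CCO[Si](C)(C)C(C)(C)C)c(O[Si](C)(C)C(C)(C)C)c1
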